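**Plan**

1. Ring B of the target (C1–C2–C3–C4–C4a–C8a) is a cyclohexene whose double bond is the aromatic C4a–C8a bond of ring A, which makes it a Diels–Alder retron.
2. The retrosynthesis first cuts the C1–aryl bond (Friedel–Crafts transform; C1 is benzylic and para to the C6 methoxy group), leaving a C1 carbinol. It then cuts C1–C2 and C3–C4 together, giving the photoenol HO–CH=C8a–C4a=CH2 of an o-tolualdehyde and a cis C2=C3 dienophile.
3. The dienophile is a 5-menthyloxybutenolide, whose lactone carbonyl and acetal carbon are the two future CH2OH carbons; the lactone is a temporary ring and the menthyl group a removable auxiliary.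
4. Forward: ring A aldehyde (two steps) → photoenolization/Diels–Alder closes ring B → LiAlH4 opens the lactone acetal to the cis diol → Friedel–Crafts arylation with guaiacol → debenzylation.
5. Stereochemistry: C2/C3 cis from the ring Z-alkene, with absolute sense from addition anti to the menthyloxy group of the (5S)-butenolide; C1 from attack of guaiacol on the C1 cation anti to the two cis hydroxymethyl groups (1,2-trans).

Key step: step 3

Remark: tetralin numbering is used throughout (C1 aryl-bearing, C2 and C3 hydroxymethyl-bearing, C4 benzylic CH2; ring A is the fused arene, ring B the saturated ring); the (5S)-menthyloxybutenolide derived from (+)-menthol is assumed to be purchasable like its enantiomer, and is otherwise made from furfural by dye-sensitised photooxygenation and acetalisation with (+)-menthol.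

**Step 1**
Reactants: 1 2-bromo-5-hydroxy-4-methoxybenzaldehyde
Product: 2 5-(benzyloxy)-2-bromo-4-methoxybenzaldehyde
Conditions: BnBr (1.2 equiv), K2CO3, DMF, rt
Reagents that add atoms: benzyl bromide, BrCc1ccccc1
Why: Williamson ether synthesis, in which the phenoxide of 1 (the only acidic site) displaces bromide from benzyl bromide by SN2; the benzyl ether shields the phenol from hydrogen abstraction by the excited aldehyde in step 3 and forms no stereocentre.

**Step 2**
Reactants: 2 5-(benzyloxy)-2-bromo-4-methoxybenzaldehyde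
Product: 3 5-(benzyloxy)-4-methoxy-2-methylbenzaldehyde
Conditions: (MeBO)3 (0.6 equiv), Pd(dppf)Cl2 (5 mol %), K2CO3, 1,4-dioxane/H2O, 100 °C
Reagents that add atoms: trimethylboroxine, CB1OB(C)OB(C)O1
Why: Suzuki–Miyaura cross-coupling, in which zerovalent palladium inserts into the C–Br bond activated by the ortho formyl group, a methyl group is transferred from the base-activated boroxine and reductive elimination installs the methyl group that becomes C4; the aldehyde and benzyl ether are inert here.

**Step 3**
Reactants: 3 5-(benzyloxy)-4-methoxy-2-methylbenzaldehyde; 4 (5S)-5-[(1S,2R,5S)-menthyloxy]furan-2(5H)-one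
Product: 6 (3S,3aS,9S,9aS)-7-(benzyloxy)-9-hydroxy-6-methoxy-3-[(1S,2R,5S)-menthyloxy]-3a,4,9,9a-tetrahydronaphtho[2,3-c]furan-1(3H)-one, via E-dienol 5 (not isolated)
Conditions: hν (350–365 nm), 4 (1.5 equiv), degassed toluene, rt
Reagents that add atoms: none
Why: Excitation of 3 and intersystem crossing give the triplet aldehyde, which abstracts a hydrogen atom from the ortho methyl group (1,5-transfer) and relaxes to the long-lived E-dienol 5 (the Z-dienol returns to 3 by a 1,5-hydrogen shift); 5 is a hydroxy-o-quinodimethane that adds to the electron-poor ring alkene of 4 in a thermal suprafacial [4+2] cycloaddition, forming C4–C3 and C1–C2 (C4–C3a and C9–C9a of 6) and restoring the aromaticity of ring A. The closest known reaction type is the photoenolization/Diels–Alder reaction of o-tolualdehydes with acrylates and butenolides. Ring B is closed by this intermolecular [4+2] cycloaddition, with the lactone of 4 carried along as a cis-fused temporary ring that holds both future hydroxymethyl carbons. C3a and C9a should be set cis by the ring Z-alkene and suprafacial addition, and their absolute configuration by approach of the diene to the face of 4 anti to the menthyloxy group on its acetal carbon (substrate control by the auxiliary); C9 should follow from the endo transition state of the E-dienol but is erased in step 5. The step needs regioselectivity (hydroxyl-bearing terminus to the α-carbon, methylene terminus to the β-carbon), which the donor hydroxyl should secure by placing the largest HOMO coefficient on the methylene terminus, and it needs excitation of 3 alone, which irradiation at 350–365 nm, where 4 is transparent, should secure.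

**Step 4**
Reactants: 6 (3S,3aS,9S,9aS)-7-(benzyloxy)-9-hydroxy-6-methoxy-3-[(1S,2R,5S)-menthyloxy]-3a,4,9,9a-tetrahydronaphtho[2,3-c]furan-1(3H)-one
Product: 7 (1S,2R,3S)-7-(benzyloxy)-2,3-bis(hydroxymethyl)-6-methoxy-1,2,3,4-tetrahydronaphthalen-1-ol
Conditions: LiAlH4 (3 equiv), THF, 0 °C → rt; then Na2SO4·10H2O
Reagents that add atoms: none
Why: Hydride reduction of a lactone, in which LiAlH4 reduces the carbonyl to the primary alkoxide, the freed hemiacetal expels menthoxide and the resulting aldehyde is reduced in turn, so both hydroxymethyl groups appear and the auxiliary is released while C2 and C3 keep their cis configuration.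

**Step 5**
Reactants: 7 (1S,2R,3S)-7-(benzyloxy)-2,3-bis(hydroxymethyl)-6-methoxy-1,2,3,4-tetrahydronaphthalen-1-ol; 8 guaiacol (2-methoxyphenol)
Product: 9 4-[(1S,2R,3S)-7-(benzyloxy)-2,3-bis(hydroxymethyl)-6-methoxy-1,2,3,4-tetrahydronaphthalen-1-yl]-2-methoxyphenol
Conditions: 8 (5 equiv), TsOH·H2O (10 mol %), (CF3)2CHOH, 0 °C → rt
Reagents that add atoms: none
Why: Friedel–Crafts alkylation of a phenol by a benzylic alcohol (SN1), in which acid in the ionising solvent turns the C1 carbinol into a cation stabilised by the para C6 methoxy group, guaiacol attacks through its position para to the hydroxyl, and because both hydroxymethyl groups shield the same face the arene should enter from the opposite face, setting C1 with the aryl trans to the C2 substituent by substrate control whatever the carbinol configuration was.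

**Step 6**
Reactants: 9 4-[(1S,2R,3S)-7-(benzyloxy)-2,3-bis(hydroxymethyl)-6-methoxy-1,2,3,4-tetrahydronaphthalen-1-yl]-2-methoxyphenol
Product: 10 (6S,7R,8S)-8-(4-hydroxy-3-methoxyphenyl)-6,7-bis(hydroxymethyl)-3-methoxy-5,6,7,8-tetrahydronaphthalen-2-ol
Conditions: H2 (1 atm), Pd/C (10 wt %), MeOH/EtOAc, rt
Reagents that add atoms: none
Why: Hydrogenolysis of the benzyl aryl ether over Pd/C frees the ring A phenol, while the doubly benzylic C1–H bond and the primary alcohols are inert, so no stereocentre is touched.

**Compound list**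

1 | 2-bromo-5-hydroxy-4-methoxybenzaldehyde | O=Cc1cc(O)c(OC)cc1Br | starting material
2 | 5-(benzyloxy)-2-bromo-4-methoxybenzaldehyde | O=Cc1cc(OCc2ccccc2)c(OC)cc1Br | intermediate
3 | 5-(benzyloxy)-4-methoxy-2-methylbenzaldehyde | O=Cc1cc(OCc2ccccc2)c(OC)cc1C | intermediate
4 | (5S)-5-{[(1S,2R,5S)-5-methyl-2-(propan-2-yl)cyclohexyl]oxy}furan-2(5H)-one | O=C1C=C[C@@H](O[C@H]2C[C@@H](C)CC[C@@H]2C(C)C)O1 | starting material
5 | (E)-[3-(benzyloxy)-4-methoxy-6-methylidenecyclohexa-2,4-dien-1-ylidene]methanol (photoenol of 3) | O/C=C1\C=C(OCc2ccccc2)C(OC)=CC1=C | intermediate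
6 | (3S,3aS,9S,9aS)-7-(benzyloxy)-9-hydroxy-6-methoxy-3-{[(1S,2R,5S)-5-methyl-2-(propan-2-yl)cyclohexyl]oxy}-3a,4,9,9a-tetrahydronaphtho[2,3-c]furan-1(3H)-one (all-cis at C3a, C9, C9a; menthyloxy trans to the ring B bonds) | O[C@@H]1c2cc(OCc3ccccc3)c(OC)cc2C[C@H]2[C@@H]1C(=O)O[C@@H]2O[C@H]1C[C@@H](C)CC[C@@H]1C(C)C | intermediate
7 | (1S,2R,3S)-7-(benzyloxy)-2,3-bis(hydroxymethyl)-6-methoxy-1,2,3,4-tetrahydronaphthalen-1-ol (all-cis triol) | O[C@@H]1c2cc(OCc3ccccc3)c(OC)cc2C[C@H](CO)[C@@H]1CO | intermediate
8 | guaiacol (2-methoxyphenol) | COc1ccccc1O | starting material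
9 | 4-[(1S,2R,3S)-7-(benzyloxy)-2,3-bis(hydroxymethyl)-6-methoxy-1,2,3,4-tetrahydronaphthalen-1-yl]-2-methoxyphenol | COc1cc([C@H]2c3cc(OCc4ccccc4)c(OC)cc3C[C@H](CO)[C@@H]2CO)ccc1O | intermediate
10 | (6S,7R,8S)-8-(4-hydroxy-3-methoxyphenyl)-6,7-bis(hydroxymethyl)-3-methoxy-5,6,7,8-tetrahydronaphthalen-2-ol (1,2-trans, 2,3-cis in tetralin numbering) | COc1cc([C@H]2c3cc(O)c(OC)cc3C[C@H](CO)[C@@H]2CO)ccc1O | target

**Step count and risks**

Total step count: 6. Longest linear sequence: 6 steps (1 → 10).

Steps most likely to fail: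

1. Step 3. Photoenolization of the electron-rich aldehyde may be inefficient (a low-lying π,π* triplet), so that photodegradation or erosion of regiocontrol overtakes the cycloaddition. The fallback generates the same dienol thermally and sets out from 2. Corey–Chaykovsky epoxidation of 2 (Me3SI, NaH, DMSO/THF) should give racemic 2-[5-(benzyloxy)-2-bromo-4-methoxyphenyl]oxirane F1. Bromine–lithium exchange (n-BuLi, MgBr2·OEt2, THF, −78 °C) followed by 4-exo opening of the oxirane at its CH2 terminus (Parham-type cyclisation) should give racemic 4-(benzyloxy)-3-methoxybicyclo[4.2.0]octa-1,3,5-trien-7-ol F2. Heating F2 with 4 in toluene at 110 °C should open the cyclobutene conrotatorily, hydroxyl outward, to dienol 5, which is trapped as before; the route is rejoined at 6.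

2. Step 5. Guaiacol may attack through a position other than the one para to its hydroxyl; the cation may lose the C2 proton and scramble C2 on re-protonation; or the C3 hydroxymethyl group may capture the cation as a bridged ether. The fallback replaces the SN1 arylation by a stereospecific cross-coupling and sets out from 7. Acylation (PivCl, pyridine, DMAP) should give (1S,2R,3S)-7-(benzyloxy)-6-methoxy-2,3-bis[(pivaloyloxy)methyl]-1,2,3,4-tetrahydronaphthalen-1-yl pivalate F3. Nickel-catalysed Suzuki-type coupling of the secondary benzylic pivalate with tris[4-(benzyloxy)-3-methoxyphenyl]boroxine (Ni(cod)2, NaOMe, toluene, 70 °C), which is known to proceed with inversion, should give {(1S,2R,3S)-7-(benzyloxy)-1-[4-(benzyloxy)-3-methoxyphenyl]-6-methoxy-1,2,3,4-tetrahydronaphthalene-2,3-diyl}bis(methylene) dipivalate F4 with the aryl trans to C2 and a regiodefined pendant ring. LiAlH4 should then give {(1S,2R,3S)-7-(benzyloxy)-1-[4-(benzyloxy)-3-methoxyphenyl]-6-methoxy-1,2,3,4-tetrahydronaphthalene-2,3-diyl}dimethanol F5, and hydrogenolysis under the conditions of step 6 rejoins the route at 10.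

3. Step 4. Retro-aldol cleavage of the C9–C9a bond in the aluminium alkoxide of the β-hydroxy lactone may compete with hydride delivery, or reduction may stall at the lactol acetal. The fallback masks the hydroxyl first and sets out from 6. Silylation (TBSOTf, 2,6-lutidine, CH2Cl2) should give (3S,3aS,9S,9aS)-7-(benzyloxy)-9-[(tert-butyldimethylsilyl)oxy]-6-methoxy-3-[(1S,2R,5S)-menthyloxy]-3a,4,9,9a-tetrahydronaphtho[2,3-c]furan-1(3H)-one F6. Reduction with i-Bu2AlH (THF, −78 °C → 0 °C) should give [(1S,2R,3S)-7-(benzyloxy)-1-[(tert-butyldimethylsilyl)oxy]-6-methoxy-1,2,3,4-tetrahydronaphthalene-2,3-diyl]dimethanol F7, and desilylation with tetrabutylammonium fluoride in THF rejoins the route at 7.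

**Further compounds**

F1 | step 3 | 2-[5-(benzyloxy)-2-bromo-4-methoxyphenyl]oxirane (racemic) | COc1cc(Br)c(C2CO2)cc1OCc1ccccc1
F2 | step 3 | 4-(benzyloxy)-3-methoxybicyclo[4.2.0]octa-1,3,5-trien-7-ol (racemic) | OC1Cc2cc(OC)c(OCc3ccccc3)cc21
F3 | step 5 | (1S,2R,3S)-7-(benzyloxy)-6-methoxy-2,3-bis[(pivaloyloxy)methyl]-1,2,3,4-tetrahydronaphthalen-1-yl pivalate | CC(C)(C)C(=O)O[C@@H]1c2cc(OCc3ccccc3)c(OC)cc2C[C@H](COC(=O)C(C)(C)C)[C@@H]1COC(=O)C(C)(C)C
F4 | step 5 | {(1S,2R,3S)-7-(benzyloxy)-1-[4-(benzyloxy)-3-methoxyphenyl]-6-methoxy-1,2,3,4-tetrahydronaphthalene-2,3-diyl}bis(methylene) dipivalate | COc1cc([C@H]2c3cc(OCc4ccccc4)c(OC)cc3C[C@H](COC(=O)C(C)(C)C)[C@@H]2COC(=O)C(C)(C)C)ccc1OCc1ccccc1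
F5 | step 5 | {(1S,2R,3S)-7-(benzyloxy)-1-[4-(benzyloxy)-3-methoxyphenyl]-6-methoxy-1,2,3,4-tetrahydronaphthalene-2,3-diyl}dimethanol | COc1cc([C@H]2c3cc(OCc4ccccc4)c(OC)cc3C[C@H](CO)[C@@H]2CO)ccc1OCc1ccccc1
F6 | step 4 | (3S,3aS,9S,9aS)-7-(benzyloxy)-9-[(tert-butyldimethylsilyl)oxy]-6-methoxy-3-[(1S,2R,5S)-menthyloxy]-3a,4,9,9a-tetrahydronaphtho[2,3-c]furan-1(3H)-one | CC(C)(C)[Si](C)(C)O[C@@H]1c2cc(OCc3ccccc3)c(OC)cc2C[C@H]2[C@@H]1C(=O)O[C@@H]2O[C@H]1C[C@@H](C)CC[C@@H]1C(C)C
F7 | step 4 | [(1S,2R,3S)-7-(benzyloxy)-1-[(tert-butyldimethylsilyl)oxy]-6-methoxy-1,2,3,4-tetrahydronaphthalene-2,3-diyl]dimethanol | CC(C)(C)[Si](C)(C)O[C@@H]1c2cc(OCc3ccccc3)c(OC)cc2C[C@H](CO)[C@@H]1CO
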